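**Plan**

- Retrosynthesis cuts, in order: the side-chain C3'–C4' bond (key step), the amide N–C1' bond, the C5–C6 aldol bond that closes ring B of the bicyclo[3.3.1]nonane, the C1–O bond made by dearomatisation of ring A, and the aryl–C8 bond.
- Forward: a 2-methoxy-L-tyrosine ester is dearomatised to ring A (spiro dienone), then epoxidised and reduced. Enol ether hydrolysis and an intramolecular aldol close ring B, the amine is acylated, and the chain is joined last on the unprotected core.
- Stereochemistry: C7 comes from L-serine-derived iodoalanine. C1 is set in the dearomatisation (chair-like capture by the Boc carbonyl), C2/C3 by epoxidation on the face of the C1 oxygen, C4 by hydride delivery anti to the epoxide, and C5/C6 in the lithium-bridged aldol. The E alkene arises in the radical fragmentation.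
- Feature that allows the key step: the C7' ketone lies three carbons from C4' (C4'–C5'–C6'–C7'=O), so C4'–C7' plus the pentyl group are the ring-opened form of 1-pentylcyclobutan-1-ol. C3' is the β-carbon of the acrylamide, made a radical acceptor by a phenylsulfonyl group that leaves in the same step.
- Numbering: ring carbons carry the target's bicyclo[3.3.1]nonane numbers throughout (C1 carbinol bridgehead, C2–C3 epoxide, C4 carbinol, C5 bridgehead, C6 carbinol, C7 N-bearing, C8 CH2, C9 ketone); ring A = C1–C5 and C9, ring B = C1, C5–C9; side chain C1' (amide C=O) to C12'; "exo" = on the face of a ring turned away from the other three-carbon bridge.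

Key step: step 13

**Step 1**
Reactants: 1 methyl (2R)-2-[(tert-butoxycarbonyl)amino]-3-iodopropanoate; 2 4-bromo-3-methoxyphenol
Product: 3 methyl (2S)-2-[(tert-butoxycarbonyl)amino]-3-(4-hydroxy-2-methoxyphenyl)propanoate
Conditions: 1 (1.5 equiv), Zn dust, I2 (cat.), DMF, 25 °C; then 2, Pd2(dba)3 (2.5 mol %), SPhos (5 mol %), 50 °C
Reagents that add atoms: none
Why: Negishi coupling of the serine-derived alkylzinc iodide with the aryl bromide should form the aryl–C8 bond without touching the C7 stereocentre, the excess zinc reagent compensating for the free phenol.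

**Step 2**
Reactants: 3
Product: 4 methyl (4S,6S)-7-methoxy-2,9-dioxo-1-oxa-3-azaspiro[5.5]undeca-7,10-diene-4-carboxylate
Conditions: PhI(OAc)2 (1.1 equiv), (CF3)2CHOH, 0 °C
Reagents that add atoms: none
Why: Oxidative phenol dearomatisation in which the Boc carbonyl oxygen, the most Lewis-basic internal nucleophile, should capture the para carbon (C1) in a six-membered chair-like transition state with loss of isobutene; C1 is set because the ester at C7 and the methoxy-bearing C9 both sit equatorial (an axial C9 would push its methoxy group over the forming ring), which places the ester cis to C9.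

**Step 3**
Reactants: 4
Product: 5 epoxy enone (C2–C3 epoxide cis to the ring oxygen on C1)
Conditions: t-BuOOH (in decane), DBU, CH2Cl2, 0 °C
Reagents that add atoms: tert-butyl hydroperoxide, CC(C)(C)OO
Why: Weitz–Scheffer nucleophilic epoxidation should act only on the unsubstituted enone (the methoxy enone is a deactivated vinylogous ester), the peroxide adding to the axial C2 from the face of the C1 ring oxygen because the other face is screened by C8 and the axial hydrogen on C7, which sets C2 and C3.

**Step 4**
Reactants: 5
Product: 6 epoxy allylic alcohol (C4–OH cis to the epoxide and to the C1 oxygen)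
Conditions: NaBH4, CeCl3·7H2O, MeOH, −40 → 0 °C
Reagents that add atoms: none
Why: Luche 1,2-reduction of the C4 ketone, with hydride expected to arrive anti to the C–O bond of the adjacent epoxide, should set C4 with the hydroxyl cis to the epoxide and leave ester, carbamate and enol ether intact.

**Step 5**
Reactants: 6
Product: 7 C4 tert-butyldimethylsilyl ether of 6
Conditions: TBSCl, imidazole, DMF, 25 °C
Reagents that add atoms: tert-butyldimethylsilyl chloride, CC(C)(C)[Si](C)(C)Cl
Why: Standard silylation of the only free hydroxyl keeps C4–O from being acylated in step 6 and makes it a poor leaving group toward allylic ionisation or β-elimination in step 8.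

**Step 6**
Reactants: 7
Product: 10 spirolactone (NHBoc at C7; epoxide C2–C3; C4–OTBS; C9 methyl enol ether), via N-Boc cyclic carbamate 8 (not isolated), via ring-opened hydroxy ester 9 (not isolated)
Conditions: Boc2O, DMAP (0.2 equiv), MeCN, 25 °C; then Cs2CO3 (0.5 equiv), MeOH, 25 °C; then evaporation from PhMe, 40 °C
Reagents that add atoms: di-tert-butyl dicarbonate, CC(C)(C)OC(=O)OC(=O)OC(C)(C)C
Why: N-Boc activation followed by methanolysis of the ring carbonyl (cleavage of N-Boc cyclic carbamates with Cs2CO3/MeOH) should release the carbonyl as dimethyl carbonate and the C1 alkoxide, which lactonises onto the methyl ester; no stereocentre is touched, and the alkoxide, being cis to the epoxide, cannot undergo epoxide migration.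

**Step 7**
Reactants: 10
Product: 11 spiro lactol (mixture of epimers at the lactol carbon C6)
Conditions: iBu2AlH (2.5 equiv), CH2Cl2, −78 °C; aq. potassium sodium tartrate
Reagents that add atoms: none
Why: Partial reduction of a γ-lactone to the lactol at low temperature is reliable and stores the C6 aldehyde as a hemiacetal, which protects C7 from epimerisation.

**Step 8**
Reactants: 11
Product: 13 bicyclic aldol (NHBoc at C7; C4–OTBS; free C1 and C6 hydroxyls), via keto lactol 12 (not isolated)
Conditions: 0.1 M HCl, THF/H2O, 0 °C; then LiN(SiMe3)2 (3.3 equiv), THF, −78 → −20 °C; AcOH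
Reagents that add atoms: water, O
Why: Hydrolysis of the methyl enol ether gives the C9 ketone, whose only enolisable position is C5, and the lithium enolate should add to the aldehyde freed from the lactolate in a 6-(enolendo)-exo-trig aldol that closes ring B; C5 is fixed by the tether (bond to C6 cis to C8), C6–OH should be exo through a lithium-bridged chair with the aldehyde oxygen beside the enolate oxygen and the N-lithiated carbamate equatorial, and the bridgehead C5 prevents dehydration of the product.

**Step 9**
Reactants: 13
Product: 14 aminotriol core as its hydrochloride (7-amino-1,4,6-trihydroxy-2,3-epoxybicyclo[3.3.1]nonan-9-one, all exo)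
Conditions: HCl (1.25 M in MeOH), 0 → 25 °C
Reagents that add atoms: hydrogen chloride, Cl
Why: Acidolysis removes the Boc and TBS groups together; the epoxide should survive because its rear face is blocked by ring B, and the C9 ketone cannot enolise (C1 quaternary, C5 bridgehead).

**Step 10**
Reactants: 15 PhSO2Na (sodium benzenesulfinate); 16 (E)-3-chloroacrylic acid
Product: 17 (E)-3-(phenylsulfonyl)acrylic acid
Conditions: H2O, 80 °C; then aq. HCl
Reagents that add atoms: none
Why: Vinylic substitution by addition–elimination of the sulfur nucleophile at the β-carbon should give the thermodynamically preferred E sulfone.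

**Step 11**
Reactants: 14; 17
Product: 18 N-[(E)-3-(phenylsulfonyl)acryloyl] derivative of the aminotriol core
Conditions: 17, EDC·HCl, HOBt, DMF, −20 °C; then 14, iPr2NEt, −20 → 0 °C
Reagents that add atoms: none
Why: Carbodiimide amide coupling should be selective for the amine over the three hydroxyls, and the preformed active ester at low temperature should acylate faster than the amine can add to the sulfonyl-bearing carbon.

**Step 12**
Reactants: 19 cyclobutanone; 20 C5H11MgBr (pentylmagnesium bromide)
Product: 21 1-pentylcyclobutan-1-ol
Conditions: THF, 0 °C; aq. NH4Cl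
Reagents that add atoms: none
Why: Grignard addition to the strained ketone gives the tertiary cyclobutanol in one step.

**Step 13**
Reactants: 18; 21
Product: 22 target
Conditions: 21 (3 equiv), Mn(OAc)3·2H2O (3.5 equiv), MeCN/AcOH (4:1), 25 °C, Ar
Reagents that add atoms: none
Why: Trivalent manganese exchanges onto the strained tertiary alcohol of 21 and the Mn–O bond homolyses with β-scission of the cyclobutane C1–C2 bond, which turns the carbinol carbon into the C7' ketone and leaves the primary 4-oxononyl radical at C4'; this nucleophilic radical adds to C3' of 18, and the resulting α-amide radical expels the benzenesulfonyl radical to form the C2'=C3' double bond. The closest known reactions are the manganese-mediated oxidative ring-opening of tertiary cyclobutanols with trapping by sulfonyl-based radical acceptors and radical alkenylation by addition–fragmentation on vinyl sulfones. No ring is closed (a four-membered ring is opened) and no stereocentre is formed; the alkene geometry should be E because the fragmentation passes through the rotamer with the chain anti to the amide and reversible sulfonyl-radical addition equilibrates any Z isomer. The step needs regioselectivity for C3' over C2', which is secured by the polarity of the acrylamide and by the fact that only the C3' adduct can fragment. It also needs chemoselectivity for the cyclobutanol over the core, which is expected because unstrained alkoxides do not fragment on Mn(OAc)3 at 25 °C, the C9 ketone has no enolisable hydrogen, and the epoxide is shielded by ring B. The expelled sulfonyl radical is taken up by a second equivalent of Mn(OAc)3 and should end as benzenesulfonic acid after aqueous work-up.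

**Compound list**

1 | methyl (2R)-2-[(tert-butoxycarbonyl)amino]-3-iodopropanoate (N-Boc-3-iodo-L-alanine methyl ester) | COC(=O)[C@H](CI)NC(=O)OC(C)(C)C | starting material
2 | 4-bromo-3-methoxyphenol | COc1cc(O)ccc1Br | starting material
3 | methyl (2S)-2-[(tert-butoxycarbonyl)amino]-3-(4-hydroxy-2-methoxyphenyl)propanoate | COC(=O)[C@H](Cc1ccc(O)cc1OC)NC(=O)OC(C)(C)C | intermediate
4 | methyl (4S,6S)-7-methoxy-2,9-dioxo-1-oxa-3-azaspiro[5.5]undeca-7,10-diene-4-carboxylate (spiro cyclic carbamate; ester cis to the methoxy-bearing ring carbon across the carbamate ring) | COC(=O)[C@@H]1C[C@@]2(C=CC(=O)C=C2OC)OC(=O)N1 | intermediate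
5 | epoxy enone: 4 with the unsubstituted enone double bond (C2=C3) converted into an epoxide whose oxygen is cis to the carbamate ring oxygen on C1 | COC(=O)[C@@H]1C[C@@]2([C@H]3O[C@H]3C(=O)C=C2OC)OC(=O)N1 | intermediate
6 | epoxy allylic alcohol: 5 with the C4 ketone reduced, C4–OH cis to the epoxide and to the C1 oxygen | COC(=O)[C@@H]1C[C@@]2([C@H]3O[C@H]3[C@@H](O)C=C2OC)OC(=O)N1 | intermediate
7 | C4 tert-butyldimethylsilyl ether of 6 | COC(=O)[C@@H]1C[C@@]2([C@H]3O[C@H]3[C@@H](O[Si](C)(C)C(C)(C)C)C=C2OC)OC(=O)N1 | intermediate
8 | N-Boc derivative of cyclic carbamate 7 | COC(=O)[C@@H]1C[C@@]2([C@H]3O[C@H]3[C@@H](O[Si](C)(C)C(C)(C)C)C=C2OC)OC(=O)N1C(=O)OC(C)(C)C | intermediate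
9 | ring-opened hydroxy ester: methyl (2S)-2-(Boc-amino)-3-(cyclohexenyl)propanoate with free tertiary C1–OH, cis C2–C3 epoxide, cis C4–OTBS and C9 methyl enol ether | COC(=O)[C@H](C[C@]1(O)[C@H]2O[C@H]2[C@@H](O[Si](C)(C)C(C)(C)C)C=C1OC)NC(=O)OC(C)(C)C | intermediate
10 | spiro γ-lactone of 9 (C1–O acylated by the C6 carboxyl; NHBoc on C7 cis to C2 and trans to C9 across the lactone ring) | O=C1O[C@@]2(C[C@@H]1NC(=O)OC(C)(C)C)[C@H]3O[C@H]3[C@@H](O[Si](C)(C)C(C)(C)C)C=C2OC | intermediate
11 | spiro lactol from 10 (C6 hemiacetal, mixture of epimers at C6) | OC1O[C@@]2(C[C@@H]1NC(=O)OC(C)(C)C)[C@H]3O[C@H]3[C@@H](O[Si](C)(C)C(C)(C)C)C=C2OC | intermediate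
12 | keto lactol: 11 with the enol ether hydrolysed to the C9 ketone (C5 now CH2) | OC1O[C@@]2(C[C@@H]1NC(=O)OC(C)(C)C)[C@H]3O[C@H]3[C@@H](O[Si](C)(C)C(C)(C)C)CC2=O | intermediate
13 | bicyclo[3.3.1]nonan-9-one with 1-OH, exo-2,3-epoxide, exo-4-OTBS, exo-6-OH and exo-7-NHBoc | CC(C)(C)OC(=O)N[C@H]1C[C@@]2(O)C(=O)[C@H]([C@H](O[Si](C)(C)C(C)(C)C)[C@@H]3O[C@@H]32)[C@H]1O | intermediate
14 | hydrochloride of the aminotriol core (1-OH, exo-2,3-epoxide, exo-4-OH, exo-6-OH, exo-7-NH2, 9-oxo; 1S,2S,3S,4S,5S,6R,7S) | Cl.N[C@H]1C[C@@]2(O)C(=O)[C@H]([C@H](O)[C@@H]3O[C@@H]32)[C@H]1O | intermediate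
15 | sodium benzenesulfinate | [Na+].[O-]S(=O)c1ccccc1 | starting material
16 | (E)-3-chloroacrylic acid | OC(=O)/C=C/Cl | starting material
17 | (E)-3-(phenylsulfonyl)acrylic acid | OC(=O)/C=C/S(=O)(=O)c1ccccc1 | intermediate
18 | (E)-3-(phenylsulfonyl)acrylamide of the aminotriol core (amide on exo-N at C7) | O=C(/C=C/S(=O)(=O)c1ccccc1)N[C@H]1C[C@@]2(O)C(=O)[C@H]([C@H](O)[C@@H]3O[C@@H]32)[C@H]1O | intermediate
19 | cyclobutanone | O=C1CCC1 | starting material
20 | pentylmagnesium bromide | CCCCC[Mg]Br | starting material
21 | 1-pentylcyclobutan-1-ol | CCCCCC1(O)CCC1 | intermediate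
22 | (E)-7-oxododec-2-enamide of the aminotriol core | CCCCCC(=O)CCC/C=C/C(=O)N[C@H]1C[C@@]2(O)C(=O)[C@H]([C@H](O)[C@@H]3O[C@@H]32)[C@H]1O | target

**Step count**

Total step count: 13. Longest linear sequence: 11 steps (steps 1–9, 11 and 13).

**Steps most likely to fail, with fallbacks**

Step 2. The oxidised phenol may be captured by the ester carbonyl or by the medium instead of by the Boc carbonyl, or the two faces of C1 may be differentiated poorly. The fallback sets out from 3 and rejoins at 10. Saponification (LiOH, THF/H2O) should give (2S)-2-(Boc-amino)-3-(4-hydroxy-2-methoxyphenyl)propanoic acid F1. PhI(OAc)2 in MeCN should then close the five-membered ring by carboxylate capture (the classical tyrosine spirolactonisation). The C1 epimer with the carbamate nitrogen trans to the methoxy-bearing ring carbon, spirolactone dienone F2, is separated by chromatography. Epoxidation with t-BuOOH/DBU on the face of the lactone oxygen should give spirolactone epoxy enone F3, and NaBH4/CeCl3·7H2O should give spirolactone epoxy alcohol F4. Silylation with TBSCl/imidazole then returns to the route at 10.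

Step 8. Acid may ionise the lactol so that the enol ether closes onto the cyclic oxocarbenium ion. Alternatively, the strongly basic second stage may cause β-elimination of the C4 silyloxy group from the C5 enolate or epimerisation at C7. The fallback sets out from 11, rejoins at 13 and forms no enolate. Sc(OTf)3 (10 mol %) in THF/H2O at 0 °C should let the methyl enol ether itself add through C5 to the aldehyde form of the lactol (Mukaiyama–Prins-type closure). Water then hydrolyses the methyl oxocarbenium ion at C9 to the ketone. No further compound is made on this way.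

Step 13. The oxidant may damage the unprotected α-ketol and triol of the core, or the ring-opening may be too slow at a temperature the core tolerates. The fallback sets out from 18, ends at 22 and generates the same radical reductively. C5H11MgBr 20 should open glutaric anhydride (THF, −78 °C) to 5-oxodecanoic acid F5. N-Hydroxyphthalimide and diisopropylcarbodiimide should convert it into 1,3-dioxoisoindolin-2-yl 5-oxodecanoate F6. Blue-light irradiation of F6 and 18 with Ru(bpy)3Cl2 (1 mol %) and Hantzsch ester in CH2Cl2 should give the 4-oxononyl radical by decarboxylation under neutral conditions. Addition–fragmentation on the vinyl sulfone then gives 22.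

**Further compounds**

F1 | step 2 | (2S)-2-[(tert-butoxycarbonyl)amino]-3-(4-hydroxy-2-methoxyphenyl)propanoic acid | OC(=O)[C@H](Cc1ccc(O)cc1OC)NC(=O)OC(C)(C)C
F2 | step 2 | spirolactone dienone (five-membered lactone on C1; NHBoc trans to the methoxy-bearing ring carbon) | O=C1O[C@@]2(C[C@@H]1NC(=O)OC(C)(C)C)C=CC(=O)C=C2OC
F3 | step 2 | spirolactone epoxy enone (C2–C3 epoxide cis to the lactone oxygen) | O=C1O[C@@]2(C[C@@H]1NC(=O)OC(C)(C)C)[C@H]3O[C@H]3C(=O)C=C2OC
F4 | step 2 | spirolactone epoxy alcohol (C4–OH cis to the epoxide) | O=C1O[C@@]2(C[C@@H]1NC(=O)OC(C)(C)C)[C@H]3O[C@H]3[C@@H](O)C=C2OC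
F0 | step 8 | none | none
F5 | step 13 | 5-oxodecanoic acid | CCCCCC(=O)CCCC(=O)O
F6 | step 13 | 1,3-dioxoisoindolin-2-yl 5-oxodecanoate | CCCCCC(=O)CCCC(=O)ON1C(=O)c2ccccc2C1=O
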